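**Retrosynthetic overview**

- The C12 hydroxyl lies γ to the C15 imide carbonyl, so O12 and C15 can be tied into a five-membered lactone (O–C12–C13–C14–C15) that is not in the target. Its last ring bond is C13–C14, and an O→N acyl shift later turns this lactone carboxamide into the hydroxy-succinimide.
- The lactone comes from the iodoacetate of a (12S)-allylic alcohol by 5-exo iodine-atom-transfer cyclization, which forms C13–C14, sets C13 from C12 and leaves C16 as CH2I for oxidation to the second carboxyl.
- The allylic alcohol comes from a C12 aldehyde (catalyst-controlled vinylzinc addition), and that from (+)-sclareolide: C2–H chlorination, lactone to Weinreb amide to exocyclic alkene, alkene shift to Δ7 to oxidize C6, deconjugation back to C8=C17, α-face hydride for the 6β-hydroxyl.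
- Ring order: rings A and B from sclareolide; temporary γ-lactone (step 10); succinimide last, by ring switch (step 14).

Key step: step 10

Remark: labdane numbering (C1–C20) is used throughout; the N-chloroamide reagent and the ligand (+)-MIB [(2R)-3-exo-morpholinoisoborneol] are taken as purchasable.

**Step 1**
Reactants: 1 (+)-sclareolide; 2 N-tert-butyl-N-chloro-3,5-bis(trifluoromethyl)benzamide
Product: 3 2α-chlorosclareolide (equatorial chloride at C2 of ring A)
Conditions: 2 (1.2 equiv), Cs2CO3, PhH, white LEDs, 55 °C
Reagents that add atoms: N-tert-butyl-N-chloro-3,5-bis(trifluoromethyl)benzamide 2, CC(C)(C)N(Cl)C(=O)c1cc(cc(c1)C(F)(F)F)C(F)(F)F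
Why: Radical-chain aliphatic C–H chlorination with an N-chloroamide: the bulky electrophilic amidyl radical abstracts hydrogen at C2, the only ring-A methylene not next to a quaternary carbon and remote from the deactivating lactone, and chlorine transfer to the C2 radical should come from the equatorial α direction because the axial β approach is blocked by the C4β and C10 methyls.

**Step 2**
Reactants: 3 2α-chlorosclareolide; 4 N,O-dimethylhydroxylamine hydrochloride
Product: 5 2α-chloro-8α-hydroxy-N-methoxy-N-methyl-13,14,15,16-tetranorlabdan-12-amide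
Conditions: 4 (3 equiv), i-PrMgCl (6 equiv), THF, −20 → 0 °C; aq. NH4Cl
Reagents that add atoms: N,O-dimethylhydroxylamine hydrochloride 4, CNOC.Cl
Why: Weinreb aminolysis of a lactone with the chloromagnesium amide of 4: acyl substitution at C12 frees the tertiary 8α-alkoxide, which cannot re-close onto the amide, and no stereocenter is touched.

**Step 3**
Reactants: 5 hydroxy Weinreb amide
Product: 6 2α-chloro-N-methoxy-N-methyl-13,14,15,16-tetranorlabd-8(17)-en-12-amide
Conditions: SOCl2, pyridine, CH2Cl2, −78 °C
Reagents that add atoms: none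
Why: Dehydration of a tertiary alcohol through its chlorosulfite by E2 elimination: the equatorial 8α leaving group has no anti-periplanar ring hydrogen, so pyridine removes a C17 methyl hydrogen and the exocyclic C8=C17 alkene should result.

**Step 4**
Reactants: 6 exocyclic alkene
Product: 7 2α-chloro-N-methoxy-N-methyl-13,14,15,16-tetranorlabd-7-en-12-amide
Conditions: (salen)CoCl [chloro(N,N′-bis(3,5-di-tert-butylsalicylidene)-1,2-cyclohexanediaminato)cobalt, C36H52ClCoN2O2, trivalent cobalt] (3 mol %), PhSiH3 (6 mol %), PhH, rt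
Reagents that add atoms: none
Why: Metal-hydride hydrogen-atom-transfer alkene isomerization: reversible hydrogen-atom addition to C17 gives the tertiary C8 radical and back-abstraction of an accessible C7 hydrogen by divalent cobalt gives the more stable trisubstituted Δ7 alkene, while the shielded tertiary C9–H, and with it the C9 configuration, should stay untouched.

**Step 5**
Reactants: 7 Δ7 alkene; 8 chromium trioxide
Product: 9 2α-chloro-N-methoxy-N-methyl-6-oxo-13,14,15,16-tetranorlabd-7-en-12-amide
Conditions: CrO3 (12 equiv), 3,5-dimethylpyrazole (12 equiv), CH2Cl2, −20 °C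
Reagents that add atoms: chromium trioxide 8, O=[Cr](=O)=O
Why: Allylic oxidation of a cycloalkene methylene to the enone with the CrO3–3,5-dimethylpyrazole complex, the reaction that converts Δ5-steroids into 7-ketones: of the allylic positions only C6 is a ring methylene next to the vinylic CH, so the Δ7-6-ketone is expected.

**Step 6**
Reactants: 9 Δ7-6-ketone
Product: 11 2α-chloro-N-methoxy-N-methyl-6-oxo-13,14,15,16-tetranorlabd-8(17)-en-12-amide, via potassium dienolate 10 (not isolated)
Conditions: KN(SiMe3)2 (1.5 equiv), THF, −78 °C; then inverse addition to AcOH/THF, −78 °C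
Reagents that add atoms: none
Why: Kinetic deconjugation of an α,β-unsaturated ketone through its extended dienolate: the hindered amide base removes a hydrogen of the exposed C17 methyl (C5–H and the tertiary C9–H are shielded by the C4 and C10 quaternary centers), and irreversible low-temperature protonation of dienolate 10 at its α-carbon C7 gives the β,γ-unsaturated ketone with the C8=C17 methylene.

**Step 7**
Reactants: 11 β,γ-unsaturated ketone
Product: 12 2α-chloro-6β-hydroxy-13,14,15,16-tetranorlabd-8(17)-en-12-al
Conditions: LiAlH4, THF, −78 → 0 °C; aq. KNaC4H4O6 (Rochelle salt)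
Reagents that add atoms: none
Why: Hydride reduction with LiAlH4 (Weinreb aldehyde synthesis for C12): hydride adds to the C6 ketone from the open α face, the β face being blocked by the axial C4β and C10 methyls, which sets the axial 6β-hydroxyl, and the Weinreb amide is reduced only to the chelated tetrahedral intermediate that releases the aldehyde on work-up.

**Step 8**
Reactants: 12 hydroxy aldehyde; 13 vinylmagnesium bromide
Product: 14 (12S)-2α-chloro-14,15-dinorlabda-8(17),13(16)-diene-6β,12-diol
Conditions: 13 and ZnCl2 (2:1), THF; 1,4-dioxane, filtration of the magnesium salts; then 12, (+)-MIB (10 mol %), toluene, 0 °C; aq. NH4Cl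
Reagents that add atoms: vinylmagnesium bromide 13, C=C[Mg]Br
Why: Catalytic enantioselective alkenylzinc addition to an aldehyde under amino-alcohol ligand control: the (+)-MIB–zinc complex should deliver the vinyl group to the Re face of the C12 aldehyde and so set (12S) by catalyst control, while the hindered 6β-hydroxyl is only converted into a spectator zinc alkoxide.

**Step 9**
Reactants: 14 allylic alcohol; 15 iodoacetic acid
Product: 16 12-O-iodoacetate of 14 (6β-hydroxyl free)
Conditions: 15 (1.2 equiv), DCC, DMAP (5 mol %), CH2Cl2, 0 °C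
Reagents that add atoms: iodoacetic acid 15, OC(=O)CI
Why: Steglich esterification: the unhindered allylic C12 hydroxyl is acylated, whereas the 6β-hydroxyl, 1,3-diaxial to the C4β and C10 methyls like a steroid 11β-hydroxyl, should remain free; the C12 configuration is retained.

**Step 10**
Reactants: 16 allylic iodoacetate
Product: 17 (12S,13R)-2α-chloro-6β-hydroxy-16-iodolabd-8(17)-en-15,12-olide (trans-β-iodomethyl γ-lactone)
Conditions: dilauroyl peroxide (0.2 equiv, in portions), PhH (0.02 M), 80 °C
Reagents that add atoms: none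
Why: Iodine-atom-transfer radical cyclization (Kharasch-type atom transfer, the haloacetate route to paraconic-acid lactones): an undecyl radical from the peroxide abstracts iodine from 16, the electrophilic C14 radical adds to C13 of the vinyl group, and the resulting primary C16 radical abstracts iodine from a second molecule of 16, so the chain isomerizes 16 into 17 without any reductant. The γ-lactone (O–C12–C13–C14–C15) closes 5-exo-trig through the C13–C14 bond; it is a temporary ring, its C12–O–C15 ester bond being absent from the target. The new stereocenter C13 is controlled by the existing C12 stereocenter: in the Beckwith–Houk transition state the bulky C11 substituent sits pseudo-equatorial, which places C16 trans to C11 (13R). The step needs 5-exo over 6-endo closure, preference for the allylic vinyl group over the C8=C17 methylene, and access to the reactive ester rotamer; the shorter exo mode and the proximity of the vinyl group (closure onto C8=C17 would be 7-exo or 8-endo) secure the first two, 80 °C at high dilution the third. Fast iodine transfer to the primary C16 radical should also forestall its 7-endo attack on C8=C17, and the 6β-hydroxyl and the C2 chloride are inert to carbon radicals.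

**Step 11**
Reactants: 17 iodomethyl lactone; 18 trimethylamine N-oxide
Product: 19 (12S,13R)-2α-chloro-6β-hydroxy-16-oxolabd-8(17)-en-15,12-olide (trans-β-formyl γ-lactone)
Conditions: Me3NO (4 equiv), NaHCO3, DMSO, 40 °C
Reagents that add atoms: trimethylamine N-oxide 18, C[N+](C)(C)[O-]
Why: Kornblum-type oxidation of a primary iodide with an amine N-oxide: SN2 displacement of iodide by the N-oxide oxygen and base-induced loss of trimethylamine give the C16 aldehyde, and because C13 is now epimerizable any cis-lactone should equilibrate to the more stable trans isomer under the bicarbonate conditions.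

**Step 12**
Reactants: 19 lactone aldehyde; 20 sodium chlorite
Product: 21 (12S,13R)-2α-chloro-6β-hydroxylabd-8(17)-en-15,12-olid-16-oic acid
Conditions: NaClO2, NaH2PO4, 2-methyl-2-butene, t-BuOH/H2O, 0 °C → rt
Reagents that add atoms: sodium chlorite 20, [Na+].[O-]Cl=O
Why: Pinnick oxidation: chlorous acid oxidizes only the aldehyde to the C16 carboxylic acid, 2-methyl-2-butene scavenges hypochlorous acid so that the C8=C17 alkene survives, and the buffered medium should not epimerize C13.

**Step 13**
Reactants: 21 lactone acid; 22 ammonia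
Product: 24 (12S,13R)-2α-chloro-6β-hydroxylabd-8(17)-en-15,12-olide-16-carboxamide, via acyl imidazole 23 (not isolated)
Conditions: 1,1′-carbonyldiimidazole (1.2 equiv), THF, rt; then NH3 (0.5 M in 1,4-dioxane, 3 equiv), 0 °C
Reagents that add atoms: ammonia 22, N
Why: Carboxyl activation as the acyl imidazole followed by ammonolysis: the acyl imidazole acylates ammonia far faster than the γ-lactone does at 0 °C, so the primary carboxamide should form with the lactone and both stereocenters intact.

**Step 14**
Reactants: 24 lactone carboxamide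
Product: 26 haterumaimide F, via potassium imidate 25 (not isolated)
Conditions: t-BuOK (1.1 equiv), THF, −20 → 0 °C; then AcOH
Reagents that add atoms: none
Why: Base-mediated intramolecular N-acylation of a primary amide by an ester (imide formation, here an O→N acyl shift): the amidate nitrogen attacks the lactone carbonyl C15 in a 5-exo-trig mode, the C12 alkoxide is expelled, and proton transfer gives the far less basic imidate 25, which makes the lactone-to-succinimide ring switch irreversible; C12 and C13 are not involved and keep their configuration, and acidification gives 26.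

**Compound list**

1 | (+)-sclareolide | C[C@@]12CC[C@H]3C(C)(C)CCC[C@]3(C)[C@H]1CC(=O)O2 | starting material
2 | N-tert-butyl-N-chloro-3,5-bis(trifluoromethyl)benzamide | CC(C)(C)N(Cl)C(=O)c1cc(cc(c1)C(F)(F)F)C(F)(F)F | starting material
3 | 2α-chlorosclareolide | C[C@@]12CC[C@H]3C(C)(C)C[C@H](Cl)C[C@]3(C)[C@H]1CC(=O)O2 | intermediate
4 | N,O-dimethylhydroxylamine hydrochloride | CNOC.Cl | starting material
5 | 2α-chloro-8α-hydroxy-N-methoxy-N-methyl-13,14,15,16-tetranorlabdan-12-amide | C[C@@]1(O)CC[C@H]2C(C)(C)C[C@H](Cl)C[C@]2(C)[C@H]1CC(=O)N(C)OC | intermediate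
6 | 2α-chloro-N-methoxy-N-methyl-13,14,15,16-tetranorlabd-8(17)-en-12-amide | C=C1CC[C@H]2C(C)(C)C[C@H](Cl)C[C@]2(C)[C@H]1CC(=O)N(C)OC | intermediate
7 | 2α-chloro-N-methoxy-N-methyl-13,14,15,16-tetranorlabd-7-en-12-amide | CC1=CC[C@H]2C(C)(C)C[C@H](Cl)C[C@]2(C)[C@H]1CC(=O)N(C)OC | intermediate
8 | chromium trioxide | O=[Cr](=O)=O | starting material
9 | 2α-chloro-N-methoxy-N-methyl-6-oxo-13,14,15,16-tetranorlabd-7-en-12-amide | CC1=CC(=O)[C@H]2C(C)(C)C[C@H](Cl)C[C@]2(C)[C@H]1CC(=O)N(C)OC | intermediate
10 | potassium 6,8(17)-dien-6-olate derived from 9 | [K+].C=C1C=C([O-])[C@H]2C(C)(C)C[C@H](Cl)C[C@]2(C)[C@H]1CC(=O)N(C)OC | intermediate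
11 | 2α-chloro-N-methoxy-N-methyl-6-oxo-13,14,15,16-tetranorlabd-8(17)-en-12-amide | C=C1CC(=O)[C@H]2C(C)(C)C[C@H](Cl)C[C@]2(C)[C@H]1CC(=O)N(C)OC | intermediate
12 | 2α-chloro-6β-hydroxy-13,14,15,16-tetranorlabd-8(17)-en-12-al | C=C1C[C@@H](O)[C@H]2C(C)(C)C[C@H](Cl)C[C@]2(C)[C@H]1CC=O | intermediate
13 | vinylmagnesium bromide | C=C[Mg]Br | starting material
14 | (12S)-2α-chloro-14,15-dinorlabda-8(17),13(16)-diene-6β,12-diol | C=C1C[C@@H](O)[C@H]2C(C)(C)C[C@H](Cl)C[C@]2(C)[C@H]1C[C@H](O)C=C | intermediate
15 | iodoacetic acid | OC(=O)CI | starting material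
16 | 12-O-iodoacetate of 14 | C=C1C[C@@H](O)[C@H]2C(C)(C)C[C@H](Cl)C[C@]2(C)[C@H]1C[C@H](OC(=O)CI)C=C | intermediate
17 | (12S,13R)-2α-chloro-6β-hydroxy-16-iodolabd-8(17)-en-15,12-olide | C=C1C[C@@H](O)[C@H]2C(C)(C)C[C@H](Cl)C[C@]2(C)[C@H]1C[C@@H]1OC(=O)C[C@H]1CI | intermediate
18 | trimethylamine N-oxide | C[N+](C)(C)[O-] | starting material
19 | (12S,13R)-2α-chloro-6β-hydroxy-16-oxolabd-8(17)-en-15,12-olide | C=C1C[C@@H](O)[C@H]2C(C)(C)C[C@H](Cl)C[C@]2(C)[C@H]1C[C@@H]1OC(=O)C[C@H]1C=O | intermediate
20 | sodium chlorite | [Na+].[O-]Cl=O | starting material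
21 | (12S,13R)-2α-chloro-6β-hydroxylabd-8(17)-en-15,12-olid-16-oic acid | C=C1C[C@@H](O)[C@H]2C(C)(C)C[C@H](Cl)C[C@]2(C)[C@H]1C[C@@H]1OC(=O)C[C@H]1C(=O)O | intermediate
22 | ammonia | N | starting material
23 | 16-acyl imidazole of 21 | C=C1C[C@@H](O)[C@H]2C(C)(C)C[C@H](Cl)C[C@]2(C)[C@H]1C[C@@H]1OC(=O)C[C@H]1C(=O)n1ccnc1 | intermediate
24 | (12S,13R)-2α-chloro-6β-hydroxylabd-8(17)-en-15,12-olide-16-carboxamide | C=C1C[C@@H](O)[C@H]2C(C)(C)C[C@H](Cl)C[C@]2(C)[C@H]1C[C@@H]1OC(=O)C[C@H]1C(N)=O | intermediate
25 | potassium salt of 26 (imide nitrogen deprotonated) | [K+].C=C1C[C@@H](O)[C@H]2C(C)(C)C[C@H](Cl)C[C@]2(C)[C@H]1C[C@H](O)[C@H]1CC(=O)[N-]C1=O | intermediate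
26 | haterumaimide F | C=C1C[C@@H](O)[C@H]2C(C)(C)C[C@H](Cl)C[C@]2(C)[C@H]1C[C@H](O)[C@H]1CC(=O)NC1=O | target

**Step count**

Total step count: 14. Longest linear sequence: 14 steps (from 1).

**Steps most likely to fail**

1. Step 6 (deconjugation). What may go wrong: loss of regiocontrol in the γ-deprotonation (removal of C9–H or C5–H instead of a C17 methyl hydrogen), or re-conjugation during the quench. Fallback with known chemistry, from 9 back to 11: Weitz–Scheffer epoxidation of 9 (H2O2, NaOH, MeOH, 0 °C; the hydroperoxide anion attacks C8 from the open α face) should give the 7α,8α-epoxy-6-ketone F1. Reductive cleavage of its Cα–O bond (SmI2, THF/MeOH, −90 °C) gives the 8α-hydroxy-6-ketone F2, which carries the same equatorial tertiary alcohol as 5. SOCl2/pyridine at −78 °C then eliminates toward C17 as in step 3 and delivers 11.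

2. Step 8 (vinylation). What may go wrong: poor facial selectivity at the α-unbranched aldehyde, or a racemic background addition promoted by residual salts. Fallback, from 12 back to 14: addition of lithium (trimethylsilyl)acetylide (n-BuLi, THF, −78 °C) to 12 gives the C12-epimeric propargylic alcohols F3. MnO2 oxidizes only this propargylic alcohol to the ynone F4. Noyori transfer hydrogenation with RuCl[(S,S)-TsDPEN](p-cymene) in i-PrOH should give the (12S)-propargylic alcohol F5. K2CO3/MeOH removes the silyl group to give the terminal alkyne F6, and semihydrogenation (H2, Lindlar catalyst Pd/CaCO3 with Pb(OAc)2, quinoline) gives 14.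

3. Step 10 (key cyclization). What may go wrong: slow closure from the unreactive ester rotamer, so that telomerization or reduction of the C14 radical competes, or erosion of the trans selectivity. Fallback, from 14 back to 17: acylation of 14 with bromoacetyl bromide (pyridine, CH2Cl2, −78 °C) gives the bromoacetate F7. N,N′-ditosylhydrazine/DBU converts it into the diazoacetate F8. Rh2(OAc)4-catalyzed intramolecular cyclopropanation of the vinyl group (CH2Cl2, slow addition) closes the same C13–C14 bond in the cyclopropane-fused lactone F9 (a 3-oxabicyclo[3.1.0]hexan-2-one with the C11 substituent exo). Homoconjugate opening of the carbonyl-activated C14–C16 bond by iodide (NaI/Me3SiCl, MeCN, 0 °C) gives iodide 17.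

**Further compounds**

F1 | step 6 | 2α-chloro-7α,8α-epoxy-N-methoxy-N-methyl-6-oxo-13,14,15,16-tetranorlabdan-12-amide | C[C@@]12O[C@@H]1C(=O)[C@H]3C(C)(C)C[C@H](Cl)C[C@]3(C)[C@H]2CC(=O)N(C)OC
F2 | step 6 | 2α-chloro-8α-hydroxy-N-methoxy-N-methyl-6-oxo-13,14,15,16-tetranorlabdan-12-amide | C[C@@]1(O)CC(=O)[C@H]2C(C)(C)C[C@H](Cl)C[C@]2(C)[C@H]1CC(=O)N(C)OC
F3 | step 8 | C12-epimeric 12-hydroxy-12-(trimethylsilylethynyl) adducts of 12 | C=C1C[C@@H](O)[C@H]2C(C)(C)C[C@H](Cl)C[C@]2(C)[C@H]1CC(O)C#C[Si](C)(C)C
F4 | step 8 | 12-oxo trimethylsilyl ynone | C=C1C[C@@H](O)[C@H]2C(C)(C)C[C@H](Cl)C[C@]2(C)[C@H]1CC(=O)C#C[Si](C)(C)C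
F5 | step 8 | (12S)-trimethylsilyl propargylic alcohol | C=C1C[C@@H](O)[C@H]2C(C)(C)C[C@H](Cl)C[C@]2(C)[C@H]1C[C@H](O)C#C[Si](C)(C)C
F6 | step 8 | (12S)-terminal propargylic alcohol | C=C1C[C@@H](O)[C@H]2C(C)(C)C[C@H](Cl)C[C@]2(C)[C@H]1C[C@H](O)C#C
F7 | step 10 | 12-O-bromoacetate of 14 | C=C1C[C@@H](O)[C@H]2C(C)(C)C[C@H](Cl)C[C@]2(C)[C@H]1C[C@H](OC(=O)CBr)C=C
F8 | step 10 | 12-O-diazoacetate of 14 | C=C1C[C@@H](O)[C@H]2C(C)(C)C[C@H](Cl)C[C@]2(C)[C@H]1C[C@H](OC(=O)C=[N+]=[N-])C=C
F9 | step 10 | cyclopropane-fused lactone (14,16-cyclo-labd-8(17)-en-15,12-olide, C11 substituent exo) | C=C1C[C@@H](O)[C@H]2C(C)(C)C[C@H](Cl)C[C@]2(C)[C@H]1C[C@@H]1OC(=O)[C@H]2C[C@@H]12
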